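Everything rests on removing ring B of the flavone and regrowing it on a finished chromone. The feature exploited is the pattern of ring B. It is a 1,4-dioxygenated benzene (O on C2' and C5') whose C3' and C4' are also oxygenated, with the chromone on C1' and hydrogen only on C6'. This is the imprint of a Dötz benzannulation. Heating the alkyne with the carbene complex should join the carbene carbon (C5') to the alkyne CH (C6'), the inner alkyne carbon (C1') to a migrating CO (C2'), and that carbon to the vinyl terminus (C3'). The precursors are a 2-ethynyl-5,6,7-trimethoxychromone and a Cr(CO)5 methoxycarbene bearing a (Z)-1,2-dimethoxyvinyl group. One O-methylation finishes.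

Key step: step 7

Remark: (Z)-1,2-dimethoxyethene is taken as a purchasable single isomer; lithiation proceeds with retention, so the two vinyl methoxy groups stay cis and the carbene complex is the 2Z isomer, whose geometry vanishes on aromatisation.

Step 1
Reactants: 1 3,4,5-trimethoxyphenol
Product: 2 1-(6-hydroxy-2,3,4-trimethoxyphenyl)ethan-1-one
Conditions: AcOH, BF3·OEt2, 85 °C; then H2O
Reagents that add atoms: acetic acid, CC(=O)O
Why: BF3-mediated Friedel–Crafts acylation (O-acetylation and Fries-type migration) can only reach the two equivalent free positions ortho to the hydroxyl group, and chelation of the resulting ortho-hydroxy ketone to boron deactivates the ring against a second acylation.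

Step 2
Reactants: 2 1-(6-hydroxy-2,3,4-trimethoxyphenyl)ethan-1-one; 3 diethyl oxalate
Product: 5 ethyl 5,6,7-trimethoxy-4-oxo-4H-chromene-2-carboxylate, via diketoester 4 (not isolated)
Conditions: NaOEt, EtOH, reflux; then conc. HCl, EtOH, reflux
Reagents that add atoms: none
Why: Crossed Claisen condensation of the methyl ketone enolate with non-enolisable diethyl oxalate gives the 2,4-dioxo ester, and acid-catalysed cyclodehydration through the ortho phenol closes the pyranone, the standard entry to chromone-2-carboxylates.

Step 3
Reactants: 5 ethyl 5,6,7-trimethoxy-4-oxo-4H-chromene-2-carboxylate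
Product: 6 2-(hydroxymethyl)-5,6,7-trimethoxy-4H-chromen-4-one
Conditions: NaBH4, EtOH, 0 °C
Reagents that add atoms: none
Why: Chemoselective hydride reduction: the ester on the oxygen-bearing, electron-poor C2 is activated enough for NaBH4 at 0 °C, whereas the C4 carbonyl is a vinylogous ester and is left alone, as is established for chromone-2-carboxylates.

Step 4
Reactants: 6 2-(hydroxymethyl)-5,6,7-trimethoxy-4H-chromen-4-one
Product: 7 5,6,7-trimethoxy-4-oxo-4H-chromene-2-carbaldehyde
Conditions: Dess–Martin periodinane, CH2Cl2, rt
Reagents that add atoms: none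
Why: Dess–Martin oxidation takes the primary allylic-type alcohol to the aldehyde under near-neutral, water-free conditions that cannot over-oxidise it or touch the chromone and the aryl ethers.

Step 5
Reactants: 7 5,6,7-trimethoxy-4-oxo-4H-chromene-2-carbaldehyde
Product: 8 2-ethynyl-5,6,7-trimethoxy-4H-chromen-4-one
Conditions: dimethyl (1-diazo-2-oxopropyl)phosphonate, K2CO3, MeOH, 0 °C to rt
Reagents that add atoms: dimethyl (1-diazo-2-oxopropyl)phosphonate (Ohira–Bestmann reagent), COP(=O)(OC)C(=[N+]=[N-])C(C)=O
Why: Seyferth–Gilbert homologation in its Ohira–Bestmann form: methanolysis frees the diazomethylphosphonate anion, which olefinates the very electrophilic aldehyde, and loss of N2 with a 1,2-hydrogen shift in the alkylidene carbene gives the terminal alkyne under a base mild enough for a 2-substituted chromone at or below room temperature.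

Step 6
Reactants: 9 (Z)-1,2-dimethoxyethene; 10 chromium hexacarbonyl, Cr(CO)6
Product: 13 pentacarbonyl[(2Z)-1,2,3-trimethoxyprop-2-en-1-ylidene]chromium, via vinyllithium 11 (not isolated), via lithium acylchromate 12 (not isolated)
Conditions: t-BuLi, THF, −78 °C; add 10, −78 °C to rt; solvent change; Me3OBF4, CH2Cl2, 0 °C
Reagents that add atoms: trimethyloxonium tetrafluoroborate, C[O+](C)C.F[B-](F)(F)F
Why: Fischer carbene synthesis: lithiation of the enol ether alpha to oxygen with retention of geometry, addition of the vinyllithium to a CO ligand of Cr(CO)6 and hard O-methylation of the acylmetalate, with the anion kept at −78 °C until chromium is present because lithium and the neighbouring methoxy group stand anti and could otherwise leave as LiOMe.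

Step 7
Reactants: 8 2-ethynyl-5,6,7-trimethoxy-4H-chromen-4-one; 13 pentacarbonyl[(2Z)-1,2,3-trimethoxyprop-2-en-1-ylidene]chromium
Product: 15 2-(2-hydroxy-3,4,5-trimethoxyphenyl)-5,6,7-trimethoxy-4H-chromen-4-one, via arene tricarbonylchromium complex 14 (not isolated)
Conditions: 13 (1.5 equiv), degassed THF (0.3 M), Ar, 50 °C; then air, CH2Cl2, rt
Reagents that add atoms: none
Why: Proposed new method: thermal loss of one CO from 13 opens a site for 8, which should insert into the Cr=C bond with its CH end bonding to the carbene carbon (C5'–C6'), after which CO migrates to the new carbene carbon to give a chromium-bound dienylketene (C1'–C2'). Ring B, the only ring formed, then closes by a 6π electrocyclisation of this ketene onto the methoxyvinyl terminus (C2'–C3'), and enolisation of the cyclohexadienone gives the phenol as its Cr(CO)3 complex 14, which air strips to 15 without taking the para-methoxyphenol on to a quinone. The closest known reaction type is the Dötz benzannulation of alkenyl(methoxy)carbene Cr(CO)5 complexes with terminal alkynes; an alkenyl unit carrying two oxygen donors combined with an alkyne conjugated to an enone has no precedent. No stereocentre is created and the alkene geometry of 13 disappears, though the 2Z isomer is preferred because it turns only hydrogen, not methoxy, into the closing triene. The regioselectivity needed rests on the terminal alkyne, whose bulky chromonyl end is kept away from the methoxycarbene carbon and therefore ends next to the new hydroxyl group. Six-membered over five-membered ring formation is favoured by chromium rather than a heavier group 6 metal, by a weakly coordinating ether solvent, by high concentration and by a temperature of only 50 °C, all of which favour CO migration.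

Step 8
Reactants: 15 2-(2-hydroxy-3,4,5-trimethoxyphenyl)-5,6,7-trimethoxy-4H-chromen-4-one
Product: 16 agehoustin B, 5,6,7-trimethoxy-2-(2,3,4,5-tetramethoxyphenyl)-4H-chromen-4-one
Conditions: MeI, K2CO3, acetone, reflux
Reagents that add atoms: iodomethane, CI
Why: Williamson ether synthesis on the only acidic OH of the molecule, with anhydrous carbonate in acetone being too weak to open the pyranone ring.

Compound list
1 | 3,4,5-trimethoxyphenol | COc1cc(O)cc(OC)c1OC | starting material
2 | 1-(6-hydroxy-2,3,4-trimethoxyphenyl)ethan-1-one | CC(=O)c1c(O)cc(OC)c(OC)c1OC | intermediate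
3 | diethyl oxalate | CCOC(=O)C(=O)OCC | starting material
4 | ethyl 4-(6-hydroxy-2,3,4-trimethoxyphenyl)-2,4-dioxobutanoate (not isolated) | CCOC(=O)C(=O)CC(=O)c1c(O)cc(OC)c(OC)c1OC | intermediate
5 | ethyl 5,6,7-trimethoxy-4-oxo-4H-chromene-2-carboxylate | CCOC(=O)c1cc(=O)c2c(OC)c(OC)c(OC)cc2o1 | intermediate
6 | 2-(hydroxymethyl)-5,6,7-trimethoxy-4H-chromen-4-one | OCc1cc(=O)c2c(OC)c(OC)c(OC)cc2o1 | intermediate
7 | 5,6,7-trimethoxy-4-oxo-4H-chromene-2-carbaldehyde | O=Cc1cc(=O)c2c(OC)c(OC)c(OC)cc2o1 | intermediate
8 | 2-ethynyl-5,6,7-trimethoxy-4H-chromen-4-one | C#Cc1cc(=O)c2c(OC)c(OC)c(OC)cc2o1 | intermediate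
9 | (Z)-1,2-dimethoxyethene | CO/C=C\OC | starting material
10 | chromium hexacarbonyl, Cr(CO)6 | O=C=[Cr](=C=O)(=C=O)(=C=O)(=C=O)=C=O | starting material
11 | (Z)-1,2-dimethoxyethenyllithium (not isolated) | [Li]/C(OC)=C/OC | intermediate
12 | lithium pentacarbonyl[(2Z)-2,3-dimethoxyprop-2-enoyl]chromate (not isolated) | [Li+].[O-]C(=[Cr](=C=O)(=C=O)(=C=O)(=C=O)=C=O)/C(OC)=C/OC | intermediate
13 | pentacarbonyl[(2Z)-1,2,3-trimethoxyprop-2-en-1-ylidene]chromium (zerovalent chromium) | O=C=[Cr](=C=O)(=C=O)(=C=O)(=C=O)=C(OC)/C(OC)=C/OC | intermediate
14 | tricarbonyl[η6-2-(2-hydroxy-3,4,5-trimethoxyphenyl)-5,6,7-trimethoxy-4H-chromen-4-one]chromium, Cr(CO)3 bound to ring B (not isolated) | COc1cc(-c2cc(=O)c3c(OC)c(OC)c(OC)cc3o2)c(O)c(OC)c1OC.O=C=[Cr](=C=O)=C=O | intermediate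
15 | 2-(2-hydroxy-3,4,5-trimethoxyphenyl)-5,6,7-trimethoxy-4H-chromen-4-one | COc1cc(-c2cc(=O)c3c(OC)c(OC)c(OC)cc3o2)c(O)c(OC)c1OC | intermediate
16 | agehoustin B, 5,6,7-trimethoxy-2-(2,3,4,5-tetramethoxyphenyl)-4H-chromen-4-one | COc1cc(-c2cc(=O)c3c(OC)c(OC)c(OC)cc3o2)c(OC)c(OC)c1OC | target

Total step count: 8. Longest linear sequence: 7 (steps 1 to 5, then 7 and 8); step 6 is the one-step side branch.

Steps most likely to fail

1. Step 7.
- What may go wrong: the donor-rich vinylcarbene intermediate may cyclise before CO migrates, giving five-membered ring formation. The electron-poor alkyne may insert sluggishly or repeatedly, leading to oligomerisation. Insertion may also occur with the opposite orientation.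
- Fallback (known chemistry only): it sets out from 2 and comes back at 16. Vilsmeier–Haack formylation (POCl3, DMF) of purchased 1,2,3,4-tetramethoxybenzene, whose two free positions are equivalent, gives 2,3,4,5-tetramethoxybenzaldehyde F1. Claisen–Schmidt condensation of this aldehyde with 2 (KOH, EtOH, rt) gives the 2'-hydroxychalcone F2. Oxidative cyclisation with catalytic I2 in DMSO at 130 °C closes the pyranone and gives 16 directly, so ring B is brought in ready-made.

2. Step 6.
- What may go wrong: anti elimination of lithium methoxide from the vinyllithium may occur before it meets chromium. Lithiation may be incomplete. The donor-rich carbene may decay during purification.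
- Fallback: it sets out from 9 and 10, comes back at 13, and uses no organolithium. Acylation of 9 with oxalyl chloride (0 °C to rt) gives (3Z)-3,4-dimethoxy-2-oxobut-3-enoyl chloride F3. Heating this to about 120 °C causes decarbonylation, the way 3-alkoxyacryloyl chlorides are made from vinyl ethers, and gives (2Z)-2,3-dimethoxyprop-2-enoyl chloride F4. Reduction of 10 with potassium graphite C8K in THF at −78 °C gives dipotassium pentacarbonylchromate K2Cr(CO)5 F5. This metalate attacks the acid chloride (Semmelhack–Hegedus route) to give the potassium acylchromate F6. Methylation with Me3OBF4 then rejoins the route at 13.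

3. Step 5.
- What may go wrong: methoxide may add in conjugate fashion at C2 and open the pyranone ring. Hemiacetal formation at the very electrophilic aldehyde may starve the olefination.
- Fallback: it sets out from 7 and comes back at 8, replacing the diazo chemistry by olefination and elimination in aprotic media. A Wittig reaction with the ylide from (bromomethyl)triphenylphosphonium bromide and NaN(SiMe3)2 in THF at −78 °C gives 2-[(Z)-2-bromoethenyl]-5,6,7-trimethoxy-4H-chromen-4-one F7. Anti elimination of hydrogen bromide with the non-nucleophilic base DBU in MeCN then gives 8.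

Further compounds
F1 | step 7 | 2,3,4,5-tetramethoxybenzaldehyde | COc1cc(C=O)c(OC)c(OC)c1OC
F2 | step 7 | (E)-1-(6-hydroxy-2,3,4-trimethoxyphenyl)-3-(2,3,4,5-tetramethoxyphenyl)prop-2-en-1-one | COc1cc(/C=C/C(=O)c2c(O)cc(OC)c(OC)c2OC)c(OC)c(OC)c1OC
F3 | step 6 | (3Z)-3,4-dimethoxy-2-oxobut-3-enoyl chloride | O=C(Cl)C(=O)/C(OC)=C/OC
F4 | step 6 | (2Z)-2,3-dimethoxyprop-2-enoyl chloride | O=C(Cl)/C(OC)=C/OC
F5 | step 6 | dipotassium pentacarbonylchromate, K2Cr(CO)5 | [K+].[K+].O=C=[Cr-2](=C=O)(=C=O)(=C=O)=C=O
F6 | step 6 | potassium pentacarbonyl[(2Z)-2,3-dimethoxyprop-2-enoyl]chromate | [K+].[O-]C(=[Cr](=C=O)(=C=O)(=C=O)(=C=O)=C=O)/C(OC)=C/OC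
F7 | step 5 | 2-[(Z)-2-bromoethenyl]-5,6,7-trimethoxy-4H-chromen-4-one | Br/C=C\c1cc(=O)c2c(OC)c(OC)c(OC)cc2o1
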